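**Plan**
- Retrosynthesis: after removal of a MOM ether from the ring A phenol, both bonds of the carbonyl next to ring B are cut, C6(ring B)–C(=O) and C(=O)–CH2. This leaves 6-bromo-2,2-dimethyl-2H-chromene, carbon monoxide and the 6-acetyl-7-(methoxymethoxy)chromene of ring A.
- Enabling feature: this carbonyl sits on C6 of ring B, para to the pyran oxygen O1, which is the bromine-bearing carbon of 4-bromophenol. On its other side is the central CH2, the methyl carbon of the acetyl group on C6 of ring A. One carbon between an aryl halide carbon and an enolate carbon can come from CO.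
- Ring A: the pyranone is annulated onto 4-bromoresorcinol, where the bromine marks the later acyl carbon and forces the linear fusion. The chromanone is taken to the chromene and the bromine is exchanged for acetyl.
- Ring B: the pyran arises from 4-bromophenol by propargyl ether formation and Claisen cyclisation. The three-carbon chain is then joined by the carbonylative coupling and the phenol is unmasked last.
- Stereochemistry: the target is achiral. The only stereocentre on the way (C4 of a racemic chromanol) is removed by dehydration.

Key step: step 8

Remark on the chemistry: diketones 21 and 22 are drawn in the diketo form; both should exist largely as chelated enols, which are tautomers of the same compounds.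

**Route**

Step 1
Reactants: 1 4-bromoresorcinol; 2 3-methylbut-2-enoic acid
Product: 4 6-bromo-7-hydroxy-2,2-dimethylchroman-4-one, via aryl enone 3 (not isolated)
Conditions: P2O5/MeSO3H (Eaton's reagent), 70 °C
Reagents that add atoms: none
Why: Friedel–Crafts acylation at the only free, unhindered activated carbon of 1 (ortho to one hydroxyl, para to the other; its counterpart carries bromine) gives enone 3, whose ortho hydroxyl closes the pyranone by intramolecular oxa-Michael addition, a standard chromanone annulation of resorcinols that halogenated resorcinols are known to survive in Pechmann-type acid condensations.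

Step 2
Reactants: 4 6-bromo-7-hydroxy-2,2-dimethylchroman-4-one
Product: 5 6-bromo-7-(methoxymethoxy)-2,2-dimethylchroman-4-one
Conditions: MOMCl, iPr2NEt, CH2Cl2, 0 °C to rt
Reagents that add atoms: chloromethyl methyl ether (MOMCl), COCCl
Why: O-alkylation of the acidic para-acyl phenol with MOMCl and an amine base is routine, and the acetal should tolerate the later hydride, organolithium and amide-base steps while staying removable by mild acid.

Step 3
Reactants: 5 6-bromo-7-(methoxymethoxy)-2,2-dimethylchroman-4-one
Product: 6 racemic 6-bromo-7-(methoxymethoxy)-2,2-dimethylchroman-4-ol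
Conditions: NaBH4, MeOH/THF, 0 °C to rt
Reagents that add atoms: none
Why: Borohydride reduction of the aryl ketone is chemoselective over the aryl bromide and the acetal; the C4 carbinol centre forms as a racemate and is destroyed in step 4.

Step 4
Reactants: 6 racemic 6-bromo-7-(methoxymethoxy)-2,2-dimethylchroman-4-ol
Product: 8 6-bromo-7-(methoxymethoxy)-2,2-dimethyl-2H-chromene, via chromanyl mesylate 7 (not isolated)
Conditions: MsCl, Et3N, CH2Cl2, 0 °C to 40 °C
Reagents that add atoms: none
Why: Mesylation and base-assisted E1 elimination: the benzylic mesylate 7 should ionise readily because the cation is stabilised by the ring oxygen (ortho) and the MOM oxygen (para), and loss of a C3 proton gives the conjugated 2H-chromene without exposing the acetal to acid (sulfonate-mediated dehydration of chroman-4-ols is well precedented).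

Step 5
Reactants: 8 6-bromo-7-(methoxymethoxy)-2,2-dimethyl-2H-chromene
Product: 11 1-[7-(methoxymethoxy)-2,2-dimethyl-2H-chromen-6-yl]ethanone, via aryllithium 9 (not isolated), via lithium hemiaminal alkoxide 10 (not isolated)
Conditions: n-BuLi, THF, −78 °C; MeC(O)N(OMe)Me, −78 to 0 °C; aq NH4Cl
Reagents that add atoms: N-methoxy-N-methylacetamide, CC(=O)N(C)OC
Why: Bromine–lithium exchange at −78 °C should outrun addition to the styrene-type double bond and give aryllithium 9, stabilised by chelation to the neighbouring MOM oxygen; Weinreb amide acylation stops at the chelated adduct 10, which releases the methyl ketone only on aqueous quench.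

Step 6
Reactants: 12 4-bromophenol; 13 3-chloro-3-methylbut-1-yne
Product: 14 1-bromo-4-[(2-methylbut-3-yn-2-yl)oxy]benzene
Conditions: DBU, CuCl2·2H2O (cat.), MeCN, 0 °C
Reagents that add atoms: none
Why: Copper-catalysed propargylic substitution of the tertiary propargyl chloride by the phenoxide is the standard entry to 1,1-dimethylpropargyl aryl ethers and avoids elimination of the chloride.

Step 7
Reactants: 14 1-bromo-4-[(2-methylbut-3-yn-2-yl)oxy]benzene
Product: 17 6-bromo-2,2-dimethyl-2H-chromene, via allenylphenol 15 (not isolated), via ortho-quinone methide 16 (not isolated)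
Conditions: PhNEt2, 190 °C
Reagents that add atoms: none
Why: Aromatic propargyl Claisen rearrangement ([3,3]), enolisation to allenylphenol 15, 1,5-hydrogen shift to ortho-quinone methide 16 and 6π oxa-electrocyclisation give the 2,2-dimethyl-2H-chromene; the two ortho carbons are equivalent, so a single regioisomer with bromine at C6 is expected.

Step 8
Reactants: 11 1-[7-(methoxymethoxy)-2,2-dimethyl-2H-chromen-6-yl]ethanone; 17 6-bromo-2,2-dimethyl-2H-chromene; 18 carbon monoxide
Product: 21 1-[7-(methoxymethoxy)-2,2-dimethyl-2H-chromen-6-yl]-3-(2,2-dimethyl-2H-chromen-6-yl)propane-1,3-dione (glyinflanin D MOM ether), via sodium enolate 19 (not isolated), via sodium diketonate 20 (not isolated)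
Conditions: Pd(dba)2 (5 mol %), Ph2P(CH2)3PPh2 (6 mol %), NaN(SiMe3)2 (2.2 equiv), CO (1 atm), THF, sealed vessel, 80 °C; aq NH4Cl
Reagents that add atoms: none
Why: Zerovalent palladium carrying the diphosphine should insert into the C6–Br bond of 17, migratory insertion of CO then gives an aroyl complex of divalent palladium, and enolate 19 displaces bromide on the metal before C–C reductive elimination, so the aryl–CO and CO–CH2 bonds form in one operation. The closest known reaction type is the palladium-catalysed carbonylative α-arylation of aryl methyl ketones with aryl bromides to 1,3-diketones, for which this catalyst and base combination is established. No ring closes and no stereocentre is created. The selectivity needed is CO uptake before enolate capture, as opposed to direct α-arylation; the CO atmosphere and the chelating three-carbon diphosphine, which favours the acyl complex, should secure it. The second equivalent of base converts the product at once into diketonate 20, which should resist a second aroylation and retro-Claisen cleavage. In the substrates, the ketone has a single enolisable site, the MOM ether prevents O-aroylation of the phenol, and the cis-disubstituted chromene double bonds next to quaternary carbons should not enter Heck chemistry.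

Step 9
Reactants: 21 glyinflanin D MOM ether
Product: 22 glyinflanin D, 1-(7-hydroxy-2,2-dimethyl-2H-chromen-6-yl)-3-(2,2-dimethyl-2H-chromen-6-yl)propane-1,3-dione
Conditions: 3 M aq HCl, MeOH, rt
Reagents that add atoms: none
Why: Acid-catalysed acetal exchange with methanol removes the MOM group, which is especially labile ortho to the chelating carbonyl, at room temperature where cyclodehydration to a flavone and addition to the chromene double bonds should stay slow.

**Compound list**
1 | 4-bromoresorcinol | Oc1ccc(Br)c(O)c1 | starting material
2 | 3-methylbut-2-enoic acid | CC(C)=CC(=O)O | starting material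
3 | 1-(5-bromo-2,4-dihydroxyphenyl)-3-methylbut-2-en-1-one | CC(C)=CC(=O)c1cc(Br)c(O)cc1O | intermediate
4 | 6-bromo-7-hydroxy-2,2-dimethylchroman-4-one | CC1(C)CC(=O)c2cc(Br)c(O)cc2O1 | intermediate
5 | 6-bromo-7-(methoxymethoxy)-2,2-dimethylchroman-4-one | CC1(C)CC(=O)c2cc(Br)c(OCOC)cc2O1 | intermediate
6 | racemic 6-bromo-7-(methoxymethoxy)-2,2-dimethylchroman-4-ol | CC1(C)CC(O)c2cc(Br)c(OCOC)cc2O1 | intermediate
7 | racemic 6-bromo-7-(methoxymethoxy)-2,2-dimethylchroman-4-yl methanesulfonate | CC1(C)CC(OS(C)(=O)=O)c2cc(Br)c(OCOC)cc2O1 | intermediate
8 | 6-bromo-7-(methoxymethoxy)-2,2-dimethyl-2H-chromene | CC1(C)C=Cc2cc(Br)c(OCOC)cc2O1 | intermediate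
9 | [7-(methoxymethoxy)-2,2-dimethyl-2H-chromen-6-yl]lithium | [Li]c1cc2C=CC(C)(C)Oc2cc1OCOC | intermediate
10 | lithium 1-[methoxy(methyl)amino]-1-[7-(methoxymethoxy)-2,2-dimethyl-2H-chromen-6-yl]ethanolate | [Li+].CC([O-])(N(C)OC)c1cc2C=CC(C)(C)Oc2cc1OCOC | intermediate
11 | 1-[7-(methoxymethoxy)-2,2-dimethyl-2H-chromen-6-yl]ethanone | CC(=O)c1cc2C=CC(C)(C)Oc2cc1OCOC | intermediate
12 | 4-bromophenol | Oc1ccc(Br)cc1 | starting material
13 | 3-chloro-3-methylbut-1-yne | CC(C)(Cl)C#C | starting material
14 | 1-bromo-4-[(2-methylbut-3-yn-2-yl)oxy]benzene | CC(C)(Oc1ccc(Br)cc1)C#C | intermediate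
15 | 4-bromo-2-(3-methylbuta-1,2-dien-1-yl)phenol | CC(C)=C=Cc1cc(Br)ccc1O | intermediate
16 | 4-bromo-6-(3-methylbut-2-en-1-ylidene)cyclohexa-2,4-dien-1-one | CC(C)=CC=C1C=C(Br)C=CC1=O | intermediate
17 | 6-bromo-2,2-dimethyl-2H-chromene | CC1(C)C=Cc2cc(Br)ccc2O1 | intermediate
18 | carbon monoxide | [C-]#[O+] | starting material
19 | sodium 1-[7-(methoxymethoxy)-2,2-dimethyl-2H-chromen-6-yl]ethenolate | [Na+].C=C([O-])c1cc2C=CC(C)(C)Oc2cc1OCOC | intermediate
20 | sodium enolate of diketone 21 (sodium diketonate) | [Na+].CC1(C)C=Cc2cc(C([O-])=CC(=O)c3cc4c(cc3OCOC)OC(C)(C)C=C4)ccc2O1 | intermediate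
21 | 1-[7-(methoxymethoxy)-2,2-dimethyl-2H-chromen-6-yl]-3-(2,2-dimethyl-2H-chromen-6-yl)propane-1,3-dione | CC1(C)C=Cc2cc(C(=O)CC(=O)c3cc4c(cc3OCOC)OC(C)(C)C=C4)ccc2O1 | intermediate
22 | glyinflanin D | CC1(C)C=Cc2cc(C(=O)CC(=O)c3cc4c(cc3O)OC(C)(C)C=C4)ccc2O1 | target

**Step count**
Total: 9 steps. Longest linear sequence: 7 steps (steps 1, 2, 3, 4, 5, 8, 9); steps 6 and 7 form the convergent ring B branch.

**Steps most likely to fail**

Step 8. Oxidative addition of the electron-rich bromide may be slow under CO, the enolate may couple without CO uptake (direct α-arylation), or the silylamide may intercept the aroyl complex. The fallback sets out from 17 and returns at 21, introducing the CO carbon in a separate step. Methoxycarbonylation of 17 (Pd(OAc)2, Xantphos, Et3N, MeOH, CO 1 atm, 70 °C) should give methyl 2,2-dimethyl-2H-chromene-6-carboxylate F1. A crossed Claisen condensation of the enolate of 11 with F1 (NaH, THF, 60 °C; aq NH4Cl) should then give 21, with the same diketonate protecting the product.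

Step 1. Hot P2O5/MeSO3H may cause migration or loss of bromine by ipso protonation, or acylation at the carbon between the two hydroxyls. The fallback sets out from 1 and returns at 8, bypassing steps 1 to 4. Pyridine-mediated chromenylation of 1 with 3-methylbut-2-enal (pyridine, 120 °C) proceeds by C-alkylation para to one hydroxyl, dehydration to an ortho-quinone methide and 6π oxa-electrocyclisation. It should give 6-bromo-2,2-dimethyl-2H-chromen-7-ol F2 directly, and MOMCl/iPr2NEt in CH2Cl2 then gives 8. Its regiocontrol and the chance of a second annulation are less predictable, which is why the longer acid route is preferred.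

Step 9. The liberated ortho-hydroxy diketone may cyclodehydrate to a flavone, or acid may add methanol across the chromene double bonds, in competition with acetal cleavage. The fallback sets out from 11 and returns at 22. The MOM group is removed at the ketone stage (3 M aq HCl, MeOH, rt), where no diketone is present, to give 1-(7-hydroxy-2,2-dimethyl-2H-chromen-6-yl)ethanone F3. F3 is then coupled with 17 and 18 under the catalyst of step 8 with 3.2 equiv of NaN(SiMe3)2, so that the phenoxide–enolate is the nucleophile. Any O-aroylation should converge on the same diketonate by a Baker–Venkataraman-type 1,5-acyl shift, and a cold buffered work-up (aq NH4Cl) should give 22 without prolonged contact with acid.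

**Further compounds**
F1 | step 8 | methyl 2,2-dimethyl-2H-chromene-6-carboxylate | COC(=O)c1ccc2OC(C)(C)C=Cc2c1
F2 | step 1 | 6-bromo-2,2-dimethyl-2H-chromen-7-ol | CC1(C)C=Cc2cc(Br)c(O)cc2O1
F3 | step 9 | 1-(7-hydroxy-2,2-dimethyl-2H-chromen-6-yl)ethanone | CC(=O)c1cc2C=CC(C)(C)Oc2cc1O
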